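At early times, averaged over Monday's and Friday's runs, target rose at 0.00733 min⁻¹, as a fraction of the charge. The percent curves lay together at charges of 0.39 M and 0.13 M, so I read both runs as one curve.

| flask | starting material | protic impurity | remark | time |
|---|---|---|---|---|
| Monday's | 0.39 M | 0.25 M | run made earlier |  |
| Friday's | 0.13 M | 0.25 M | run made earlier |  |
| blue | 0.26 M | 0.250 M |  | 6.0 h |
| grey | 0.26 M | 0.800 M |  | 6.0 h |
| ochre | 0.26 M | 2.50 M |  | 6.0 h |

| run | time / min | target / % | starting material / % |
|---|---|---|---|
| Monday's | 6.00 | 4.5 | 87.2 |
| Monday's | 12.0 | 8.1 | 76.9 |
| Monday's | 30.0 | 17.3 | 53.9 |
| Monday's | 80.0 | 32.1 | 23.2 |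
| Friday's | 6.00 | 4.3 | 86.9 |
| Friday's | 12.0 | 9.3 | 76.2 |
| Friday's | 30.0 | 17.6 | 53.9 |
| Friday's | 80.0 | 31.6 | 22.7 |

(standard deviation of a reading: 0.5 percentage points)

- "hardly changes" means that all values lie within two and a half points (for a concentration: within two and a half percent of the largest)
- no earlier run changes the charge of protic impurity; that part of a forecast is a guess

* amount of target at the end, in percent of the starting material charged for blue, grey, ochre, in this order
* the shape of the row from first to last (falls, then rises / hardly changes / falls all the way / rises, then falls / rises all the way)

I averaged the runs and divided target gained by starting material lost, so that time dropped out. Up to 6.00 min that gave 0.340. Between 30.0 min and 80.0 min the slope of target sagged to 0.00288 min⁻¹. That was the knee. But the ratio rose to 0.465. I called this reading the late share, the fraction of target gained per fraction of starting material lost, a selectivity taken late in the run. By 80.0 min in Monday's run, target, at 32.1%, had crossed above starting material, at 23.2%.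

I then let the starting material left at that reading go on at the late share. So I reckoned that target would level off at 42.5% in blue, whose charge of protic impurity matched the earlier runs. No run varied protic impurity, so I had no number for grey or ochre. I kept one estimate, with the charge of starting material and the time held as in blue: starting material diverted elsewhere costs target at the late share.

The forecast gave 59%, 58% and 57%, shape hardly changes, and it held that “the pool still drains to target”. For blue, its 59% stood above my level of 42.5%.

The flasks gave 43.8%, 40.2% and 32.0%: the row falls all the way.

    starting material ⇌ other conformer (K = 1.70, k = 0.810 h⁻¹)
    starting material → target (k = 0.470 h⁻¹)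
    other conformer → isomer of the product (k = 0.840 h⁻¹)
    other conformer ⇌ third conformer (K = 2.30, k = 0.190 h⁻¹)
    third conformer → third product (k = 0.940 h⁻¹)
    starting material + protic impurity → quenched substrate (k = 0.180 L mol⁻¹ h⁻¹)

The largest single effect on the fall from blue to ochre was the reaction of starting material with protic impurity: with it taken away, the change of −12 percentage points became 0 points. At 6.00 h, grey held 12.1% of quenched substrate against 4.10% in blue, so the late share of 0.465 put grey's target at 40.1%, and the flask gave 40.2%. Ochre held 30.2% of quenched substrate, so the same share put its target at 31.7%, and the flask gave 32.0%.

(All runs come from a simulation for an exercise; the scatter is artificial.)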